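## Structural features

The target is a lignan-type 2,3,4-trisubstituted tetrahydrofuran (O1, C2, C3, C4, C5). C2 carries a 4-hydroxy-3-methoxyphenyl ring, C3 a hydroxymethyl group (C3a), and C4 a secondary benzylic carbinol (C4a) with a second, identical aryl ring; C5 is a plain methylene. Four stereocentres stand in a row, C2–C3–C4–C4a. They read (2R,3S,4S) in the ring and (R) at C4a, with the C2 aryl trans to C3a and with C3a and C4a cis on the ring. Both benzylic C–O bonds (C2–O1 and C4a–OH) lie para to a phenolic oxygen. Acid therefore ionises them through quinone-methide-like cations, which leads to epimerisation or to closure of the C3a hydroxyl onto C4a. The same bonds can be lost under forcing hydrogenolysis, and the free phenols are easily oxidised. The real difficulty is the exocyclic centre C4a, which has to be set relative to the ring, together with the crowded cis C3/C4 arrangement. The feature used here is that C3a and C4a sit on the same face and both end as C–OH. A temporary C3a–C4a bond turns them into members of a cyclobutane (C3–C4–C4a–C3a) fused to the tetrahydrofuran, where C4a becomes a ring stereocentre ruled by the convex face. Because the two aryl rings are identical, both halves can come from one aldehyde.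

## Logic of the disconnections

16 to 15. The two phenolic O–CH2Ph bonds are restored. The phenols are masked until the end because they are what makes the benzylic C–O bonds labile and the arenes oxidisable. All earlier steps then deal with ethers that are stable to base, hydride and peracid. The forward step must cleave two aryl benzyl ethers and leave C2–O1 and C4a–OH untouched.

15 to 14. The hydroxyls on C3a and C4a are tied together by restoring the acyl bond C3a–O(C4a). A cis 1,4-diol is the reduced form of a γ-lactone. C4a becomes a ring atom of a cis-fused dioxabicyclo[3.3.0]octane, and C3a rises to the acid level. The forward reduction only has to be free of acid.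

14 to 13. The oxygen between C3a and C4a is taken out: the C4a–O bond is cut and the C3a–C4a bond restored. Oxygen insertion with retention carries a C–C-defined configuration over into the C–O centre. The second heterocycle becomes a carbocycle that a cycloaddition can make. The forward step demands that C4a migrates and C3 does not. The para-alkoxy donor on the C4a aryl and the inductive pull of O1 on C3 both favour this.

13 to 12 to 11. C3a=O goes back to C3a–OH and then to C3a–B. Boron is an oxygen placeholder that survives the photochemistry and steers the radical addition. The configuration at C3a ceases to matter. In 13, C4a is α to the carbonyl, so a misplaced aryl group can still be equilibrated to the convex face. The forward steps need mild two-electron oxidants.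

11 to 10. The C3–C4 and C3a–C4a bonds are cut. Both rings open and three controlled stereocentres disappear, which leaves an acyclic diene ether with one stereocentre, C2. The forward step must excite only the styrene, close five- before four-membered, and read the face from C2.

10 to 8 and 9. The C3a–B bond is cut. A terminal alkyne accepts B–H syn and terminally, which fixes the (E) geometry. The disubstituted styrene must stay untouched.

8 through 7 to 6 and 4. The O1–C5 bond is cut and the alkyne C–Si bond restored. The molecule falls into two halves of nearly equal size. The C2–O bond is never broken, so the configuration is carried through. The forward alkylation must avoid base-induced propargyl–allenyl isomerisation.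

6 to 1 and 5. The C2–C3 bond is cut. This is the only enantioselective event of the plan, and it needs attack on the Re face of 1.

4 through 3 to 1 and 2. The C5–Br bond goes back to a transposed C4a–OH, and then the C4a–C4 bond is cut. Both halves now come from 1. The forward bromination must place the halide on the terminal carbon with (E) geometry, and conjugation with the arene enforces both.

## Other disconnections considered

Alternative 1: The cut removes the C4–C5 bond of the tetrahydrofuran and the C4a–O bond of the bicyclic lactone A2. A2 is 14 with a tosylate in place of the benzyl ether on the C2 aryl ring. Both bonds lead back to the cis-5,6-disubstituted 1,3-dioxan-4-one A1, where C5 is the acetal methylene, C3a the ring carbonyl and C4=C4a an (E)-styryl branch on C3.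
- Forward key step: Me3SiOTf would ionise the acetal of A1 to an O1=C5H2 oxocarbenium ion and a silyl carboxylate. The styrene would attack through C4, because that leaves the charge on benzylic C4a, and the carboxylate would trap that cation.
- In its favour: two rings, two bonds and two stereocentres would form at once, with every carbon already at its final oxidation level.
- Against it here: the conditions are strongly Lewis acidic on a substrate with a benzylic C2–O1 bond. A 2-oxonia-Cope shift (C2–C3 broken, C5–C4a made) can scramble C2 and C3, which is why the C2 aryl must be deactivated as a sulfonate. The two aryl rings then need different protection, two different aldehydes and an extra deprotection. A1 also needs an α-selective, enantio- and diastereoselective aldol of a styrylacetic acid derivative, which tends to conjugate or to react at the γ-carbon.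
- On structure: no sacrificial bond is needed, which is a point for this alternative.
- On mechanism: a long-lived cation at C4a relies on thermodynamic exo capture. The chosen route keeps every step after the bromide free of acid and sets C4a inside a ring.
- On step economy: A2 stands where 14 stands, so steps 7 to 9 have no counterpart and this alternative is the better one after its key step. The gain is partly spent on building A1 and on the double deprotection.

Alternative 2: The cut removes O1–C2, C3–C4 and the lactone acyl C–O bond of A5, which is 14 with a methyl ester in place of H3. It leads back to the cis-epoxy alcohol A3 and the arylidene malonate A4.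
- Forward key step: the alkoxide of A3 would add to A4. The malonate anion would open the epoxide at C4 with inversion (5-exo-tet), and the freed C4a alkoxide would lactonise onto the cis ester.
- In its favour: this is the most convergent of all the plans, with three bonds and two rings from two simple partners. The oxa-Michael step is reversible, so C2 can settle to the exo aryl. C4 and C4a are defined by the epoxide.
- Against it here: enantioselective epoxidation of a (Z)-cinnamyl alcohol is the weak case of the Sharpless reaction. An epoxide next to a para-alkoxyaryl ring ionises very easily. Attack at benzylic C4a (6-endo) and Payne migration both compete with the wanted attack at C4. The extra ester has to be removed by a hot Krapcho reaction on a lactone with a labile benzylic C–O bond.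
- On structure: the plan carries a superfluous carbon where the chosen plan carries a superfluous bond, so the two are equal on this point.
- On mechanism: the anionic cascade is milder than a cationic one, but it depends on a regiochemistry that the substrate's electronics oppose. The 5-exo radical closure of the chosen route is favoured by both the tether and boron.
- On step economy: A5 is one step from 14, so this alternative is the better one if A3 can be had in high enantiopurity.

Alternative 3: The cut removes both lactone acyl C–O bonds (at C5 and C3a) of the twofold-symmetric bislactone A7 and takes C2 and C4a back to ketones. This gives the dimethyl diaroylsuccinate A6, the oxidative dimer of a β-keto ester.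
- Forward key step: asymmetric transfer hydrogenation with dynamic kinetic resolution would reduce both ketones of the epimerising A6, and each alkoxide would lactonise across the C3–C4 bond.
- In its favour: all four stereocentres would come from one catalytic operation on a symmetric, very short precursor. In stereocentres set per step it is the better plan, and it needs no protecting-group differentiation.
- Against it here: one isomer must emerge from a double resolution among many. Electron-rich, hindered aryl ketones reduce slowly, and the 1,4-diketone can cyclise to a furan in formic acid. The target is not symmetric. A7 would be reduced to the tetraol A8, and only one half may then close to the ether (C2–O onto activated C5) to reach 15. The second closure to the furofuran is just as easy, so the end game is a selectivity problem of mono- against bis-cyclisation.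
- On structure: it exploits the hidden symmetry of the carbon skeleton but fights the unsymmetrical oxygen pattern, which the chosen plan builds in from the start.
- On mechanism: catalyst control at C2 and C4a is direct, whereas the chosen route relays everything from C2.
- On step economy: it is shorter up to A7 and uncertain after it.

Key step: step 6

Assumption: 1 is bought as such (a catalogue chemical, the O-benzyl ether of vanillin).
Remark: the locants O1, C2–C5, C3a and C4a of 16 are used for the corresponding atoms of every intermediate. The descriptor changes at C2 (S in 6 and 7, R from 8 on) and at C3 come from CIP priorities only; no bond at these centres is broken.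

Step 1
Reactants: 1 4-(benzyloxy)-3-methoxybenzaldehyde; 2 vinylmagnesium bromide
Product: 3 rac-1-[4-(benzyloxy)-3-methoxyphenyl]prop-2-en-1-ol
Conditions: THF, 0 °C; aq. NH4Cl
Reagents that add atoms: none
Why: Grignard 1,2-addition to a non-enolisable aromatic aldehyde forms the C4a–C4 bond. The carbinol centre may be racemic because the next step flattens it.

Step 2
Reactants: 3 rac-1-[4-(benzyloxy)-3-methoxyphenyl]prop-2-en-1-ol
Product: 4 1-(benzyloxy)-4-[(E)-3-bromoprop-1-en-1-yl]-2-methoxybenzene
Conditions: PBr3 (0.4 equiv), Et2O, 0 °C; cold aq. NaHCO3 wash, used at once without chromatography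
Reagents that add atoms: phosphorus tribromide, BrP(Br)Br
Why: Bromination with allylic transposition (SN1/SN2′): the activated alcohol ionises to an aryl-conjugated allyl cation that bromide captures at the terminal carbon C5. Any secondary bromide should equilibrate to the conjugated (E)-cinnamyl bromide, the thermodynamic product.

Step 3
Reactants: 1 4-(benzyloxy)-3-methoxybenzaldehyde; 5 ethynyltrimethylsilane
Product: 6 (S)-1-[4-(benzyloxy)-3-methoxyphenyl]-3-(trimethylsilyl)prop-2-yn-1-ol
Conditions: 5 (3 equiv), Et2Zn (3 equiv), (R)-BINOL (20 mol%), Cy2NH (5 mol%), Et2O, rt; then Ti(OiPr)4 (50 mol%); then 1, rt; aq. NH4Cl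
Reagents that add atoms: none
Why: Catalytic asymmetric alkynylzinc addition to an aromatic aldehyde under a BINOL–titanium complex, the substrate class this reaction type suits best. C2 is set by the ligand: Re-face attack is needed, and (R)-BINOL is expected to give it as the mirror image of the Si-face delivery shown by (S)-BINOL–titanium in organozinc additions to aryl aldehydes. The sense would be confirmed by Mosher ester analysis before going on.

Step 4
Reactants: 6 (S)-1-[4-(benzyloxy)-3-methoxyphenyl]-3-(trimethylsilyl)prop-2-yn-1-ol; 4 1-(benzyloxy)-4-[(E)-3-bromoprop-1-en-1-yl]-2-methoxybenzene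
Product: 8 1-(benzyloxy)-4-[(1R)-1-{[(E)-3-[4-(benzyloxy)-3-methoxyphenyl]prop-2-en-1-yl]oxy}prop-2-yn-1-yl]-2-methoxybenzene, via trimethylsilyl alkyne ether 7 (not isolated)
Conditions: NaH (1.1 equiv), THF–DMF, 0 °C; 4 (1.2 equiv), Bu4NI (10 mol%), 0 °C to rt; then MeOH, K2CO3 (0.3 equiv), rt
Reagents that add atoms: none
Why: Williamson ether synthesis (SN2 at the primary allylic carbon C5) forms O1–C5 without touching the C2–O bond, so the configuration is kept. Methanolysis of the alkynyl C–Si bond follows in the same flask. Low temperature and only a slight excess of base guard against propargyl–allenyl isomerisation.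

Step 5
Reactants: 8 terminal alkyne ether (R at C2); 9 pinacolborane
Product: 10 2-[(1E,3R)-3-[4-(benzyloxy)-3-methoxyphenyl]-3-{[(E)-3-[4-(benzyloxy)-3-methoxyphenyl]prop-2-en-1-yl]oxy}prop-1-en-1-yl]-4,4,5,5-tetramethyl-1,3,2-dioxaborolane
Conditions: 9 (1.3 equiv), Cp2ZrHCl (10 mol%), Et3N (10 mol%), CH2Cl2, rt to 40 °C; rapid filtration through Et3N-deactivated silica
Reagents that add atoms: none
Why: Zirconium-catalysed alkyne hydroboration: syn hydrozirconation places the metal on the terminal carbon, and exchange with the B–H bond releases the (E)-alkenyl boronate. The disubstituted styrene hydrozirconates far more slowly than a terminal alkyne, and with zirconium on C3a there is no β-alkoxide to eliminate.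

Step 6
Reactants: 10 (E)-alkenyl pinacol boronate of the aryl carbinol cinnamyl ether (R at C2)
Product: 11 2-[(1R,2R,5S,6R)-2,6-bis[4-(benzyloxy)-3-methoxyphenyl]-3-oxabicyclo[3.2.0]heptan-7-yl]-4,4,5,5-tetramethyl-1,3,2-dioxaborolane (cis-fused, both aryl groups exo, either epimer at the boron-bearing carbon)
Conditions: Ir[dF(CF3)ppy]2(dtbbpy)PF6 (1 mol%), MeCN (0.02 M), argon-sparged, 450 nm LEDs, rt
Reagents that add atoms: none
Why: Triplet energy transfer from the photoexcited iridium complex reaches only the 3,4-dialkoxystyrene (C4=C4a), because the alkenyl boronate and the isolated arenes have much higher triplet energies; the closest known reaction type is the visible-light, triplet-sensitised intramolecular styrene–alkene [2+2] cycloaddition to 3-oxabicyclo[3.2.0]heptanes, which accepts alkenyl pinacol boronates. The twisted styrene triplet reacts as a 1,2-diradical whose non-benzylic carbon C4 adds to C3 in a 5-exo-trig closure (tetrahydrofuran ring, C3–C4 bond), a regiochemistry secured by the three-atom tether and by stabilisation of the new C3a radical through the empty boron p orbital. Intersystem crossing of the benzylic/α-boryl 1,4-diradical is followed by radical recombination of C3a with C4a, a four-membered closure that completes the cyclobutane. C3 is set against the only existing stereocentre: in the chair-like transition state the C2 aryl group lies pseudo-equatorial, which puts it trans to the C3–C3a bond. C4 is set by strain, since only the diradical with C3a and C4a cis can close, while the trans diradical fragments back to the diene and is recycled. C4a is set at the second bond formation, where the freely rotating benzylic radical closes with its aryl group on the convex face, so photochemical E/Z scrambling of the styrene is of no consequence. C3a may form as either epimer, which does not matter because it becomes a carbonyl carbon in step 8. The step needs chemoselective excitation, exclusion of oxygen and dilution against intermolecular dimerisation, and a substrate with one low-energy chromophore and a short tether meets these needs.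

Step 7
Reactants: 11 bicyclic pinacol boronate
Product: 12 (1S,4R,5S,7R)-4,7-bis[4-(benzyloxy)-3-methoxyphenyl]-3-oxabicyclo[3.2.0]heptan-6-ol (cis-fused, both aryl groups exo, carbinol epimers at C3a)
Conditions: NaBO3·4H2O (5 equiv), THF–H2O (1:1), rt
Reagents that add atoms: sodium perborate, [Na+].[O-]OB=O
Why: Oxidation of a secondary alkyl boronate by 1,2-migration from boron to oxygen with retention. Perborate is milder than alkaline peroxide and leaves the benzyl ethers and the benzylic ether alone.

Step 8
Reactants: 12 bicyclic cyclobutanol (epimers at C3a)
Product: 13 (1S,4R,5R,7R)-4,7-bis[4-(benzyloxy)-3-methoxyphenyl]-3-oxabicyclo[3.2.0]heptan-6-one (cis-fused, both aryl groups exo)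
Conditions: Pr4N[RuO4] (5 mol%), NMO (1.5 equiv), 4 Å MS, CH2Cl2, rt
Reagents that add atoms: none
Why: Ley–Griffith oxidation, a two-electron process that does not open cyclobutanols by radical cleavage, merges both carbinol epimers into one ketone. C4a is now α to the carbonyl, so the weak amine base present should equilibrate any endo aryl to the more stable exo position, while the cis fusion holds C3. Strong base is avoided because O1 is β to the ketone.

Step 9
Reactants: 13 bicyclic cyclobutanone
Product: 14 (1R,4R,5S,8R)-4,8-bis[4-(benzyloxy)-3-methoxyphenyl]-3,7-dioxabicyclo[3.3.0]octan-2-one (cis-fused, both aryl groups exo)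
Conditions: mCPBA (1.3 equiv), NaHCO3 (3 equiv), CH2Cl2, 0 °C
Reagents that add atoms: 3-chloroperoxybenzoic acid, O=C(OO)c1cccc(Cl)c1
Why: Baeyer–Villiger oxidation, made fast by release of cyclobutanone strain. The secondary benzylic carbon C4a, backed by a para-alkoxy donor, should migrate in preference to C3, whose aptitude is lowered by the neighbouring C2–O1 bond. Migration goes with retention, so the exo aryl configuration becomes (R) at the C4a–O centre, and the buffer prevents acid ionisation of the new benzylic ester bond.

Step 10
Reactants: 14 bicyclic lactone
Product: 15 (R)-[4-(benzyloxy)-3-methoxyphenyl][(3S,4S,5R)-5-[4-(benzyloxy)-3-methoxyphenyl]-4-(hydroxymethyl)oxolan-3-yl]methanol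
Conditions: LiAlH4 (2 equiv), THF, 0 °C; aq. potassium sodium tartrate
Reagents that add atoms: none
Why: Hydride reduction of the γ-lactone takes C3a to the primary alcohol and frees the C4a hydroxyl, which completes the cutting of the temporary tether. No stereocentre is touched, and the non-acidic work-up avoids ionisation at C4a.

Step 11
Reactants: 15 dibenzyl ether of the target
Product: 16 (R)-(4-hydroxy-3-methoxyphenyl)[(3S,4S,5R)-5-(4-hydroxy-3-methoxyphenyl)-4-(hydroxymethyl)oxolan-3-yl]methanol
Conditions: H2 (1 atm), 10% Pd/C, EtOAc–EtOH, rt, stopped as soon as 15 is consumed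
Reagents that add atoms: none
Why: Catalytic hydrogenolysis: under neutral, acid-free conditions aryl benzyl ethers cleave much faster than a secondary benzylic alcohol or a cyclic benzylic ether. Close monitoring should therefore free both phenols and keep C4a–OH and C2–O1.

## Compound list

1 | 4-(benzyloxy)-3-methoxybenzaldehyde | O=Cc1ccc(OCc2ccccc2)c(OC)c1 | starting material
2 | vinylmagnesium bromide | C=C[Mg]Br | starting material
3 | rac-1-[4-(benzyloxy)-3-methoxyphenyl]prop-2-en-1-ol | C=CC(O)c1ccc(OCc2ccccc2)c(OC)c1 | intermediate
4 | 1-(benzyloxy)-4-[(E)-3-bromoprop-1-en-1-yl]-2-methoxybenzene | BrC/C=C/c1ccc(OCc2ccccc2)c(OC)c1 | intermediate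
5 | ethynyltrimethylsilane | C#C[Si](C)(C)C | starting material
6 | (S)-1-[4-(benzyloxy)-3-methoxyphenyl]-3-(trimethylsilyl)prop-2-yn-1-ol | C[Si](C)(C)C#C[C@@H](O)c1ccc(OCc2ccccc2)c(OC)c1 | intermediate
7 | [(3S)-3-[4-(benzyloxy)-3-methoxyphenyl]-3-{[(E)-3-[4-(benzyloxy)-3-methoxyphenyl]prop-2-en-1-yl]oxy}prop-1-yn-1-yl]trimethylsilane | C[Si](C)(C)C#C[C@@H](OC/C=C/c1ccc(OCc2ccccc2)c(OC)c1)c1ccc(OCc2ccccc2)c(OC)c1 | intermediate
8 | 1-(benzyloxy)-4-[(1R)-1-{[(E)-3-[4-(benzyloxy)-3-methoxyphenyl]prop-2-en-1-yl]oxy}prop-2-yn-1-yl]-2-methoxybenzene | C#C[C@@H](OC/C=C/c1ccc(OCc2ccccc2)c(OC)c1)c1ccc(OCc2ccccc2)c(OC)c1 | intermediate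
9 | pinacolborane | CC1(C)OBOC1(C)C | starting material
10 | (1E,3R)-alkenyl pinacol boronate of the aryl carbinol (E)-cinnamyl ether | CC1(C)OB(/C=C/[C@@H](OC/C=C/c2ccc(OCc3ccccc3)c(OC)c2)c2ccc(OCc3ccccc3)c(OC)c2)OC1(C)C | intermediate
11 | (1R,2R,5S,6R)-2,6-diaryl-3-oxabicyclo[3.2.0]heptan-7-yl pinacol boronate, aryl = 4-(benzyloxy)-3-methoxyphenyl, both exo, C7 epimers | COc1cc([C@@H]2C(B6OC(C)(C)C(C)(C)O6)[C@@H]3[C@H]2CO[C@H]3c4ccc(OCc5ccccc5)c(OC)c4)ccc1OCc1ccccc1 | intermediate
12 | (1S,4R,5S,7R)-4,7-bis[4-(benzyloxy)-3-methoxyphenyl]-3-oxabicyclo[3.2.0]heptan-6-ol, C6 epimers | COc1cc([C@@H]2C(O)[C@@H]3[C@H]2CO[C@H]3c4ccc(OCc5ccccc5)c(OC)c4)ccc1OCc1ccccc1 | intermediate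
13 | (1S,4R,5R,7R)-4,7-bis[4-(benzyloxy)-3-methoxyphenyl]-3-oxabicyclo[3.2.0]heptan-6-one | COc1cc([C@@H]2C(=O)[C@@H]3[C@H]2CO[C@H]3c4ccc(OCc5ccccc5)c(OC)c4)ccc1OCc1ccccc1 | intermediate
14 | (1R,4R,5S,8R)-4,8-bis[4-(benzyloxy)-3-methoxyphenyl]-3,7-dioxabicyclo[3.3.0]octan-2-one | COc1cc([C@@H]2OC(=O)[C@@H]3[C@H]2CO[C@H]3c4ccc(OCc5ccccc5)c(OC)c4)ccc1OCc1ccccc1 | intermediate
15 | (R)-[4-(benzyloxy)-3-methoxyphenyl][(3S,4S,5R)-5-[4-(benzyloxy)-3-methoxyphenyl]-4-(hydroxymethyl)oxolan-3-yl]methanol | COc1cc([C@H](O)[C@@H]2CO[C@@H](c3ccc(OCc4ccccc4)c(OC)c3)[C@@H]2CO)ccc1OCc1ccccc1 | intermediate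
16 | (R)-(4-hydroxy-3-methoxyphenyl)[(3S,4S,5R)-5-(4-hydroxy-3-methoxyphenyl)-4-(hydroxymethyl)oxolan-3-yl]methanol | COc1cc([C@H](O)[C@@H]2CO[C@@H](c3ccc(O)c(OC)c3)[C@@H]2CO)ccc1O | target

## Step count and least certain steps

Total: 11 steps. The longest linear sequence is 10 steps (1, 3, 4, 8, 10, 11, 12, 13, 14, 15, 16; steps 1, 2, 4–11). The other branch (steps 3, 4–11) has 9.

Step 6 (key step).
- Risk: facial discrimination by the single C2 stereocentre may be only moderate in the first bond formation.
- Risk: light may be wasted in E/Z isomerisation and in reversal of the diradical.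
- Risk: the very electron-rich styrene may quench the strongly oxidising excited complex by electron transfer.
- Risk: long irradiation may erode the C–B bond and the doubly activated C2 ether.
- First adjustment: change to a neutral, weakly oxidising sensitiser of similar triplet energy, fac-Ir(dFppy)3.
- Fallback: keep the two bonds but replace the boron marker. Setting out from 8, platinum-catalysed hydrosilylation with benzyldimethylsilane (Pt2(dvtms)3, dvtms = 1,3-divinyltetramethyldisiloxane, P(t-Bu)3, THF) would give the (E)-alkenyl(benzyl)dimethylsilane F1. This compound is robust and can be chromatographed. The same sensitised cycloaddition would give the bicyclic cyclobutylsilane F2, whose diastereomers can be separated without loss of the marker. Tamao–Fleming oxidation (Bu4NF, THF; then H2O2, KHCO3, MeOH) would exchange silicon for hydroxyl with retention and rejoin the route at 12.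

Step 9.
- Risk: C3 may migrate in competition with C4a, because both are secondary carbons of a strained ring, and acid may ionise the new benzylic ester bond.
- Fallback: cut the same C3a–C4a bond oxidatively and set C4a again under catalyst control. Setting out from 13, soft enolisation toward the benzylic side (t-BuMe2SiOTf, Et3N, CH2Cl2, 0 °C; the bridgehead enol is too strained to compete) would give the aryl-conjugated silyl enol ether F3. Ozonolysis with a dye end-point (O3, CH2Cl2–MeOH, −78 °C; Me2S) would give the cis keto acid F4. Noyori–Ikariya transfer hydrogenation (RuCl(p-cymene)[(R,R)-TsDPEN], HCO2H–Et3N) should deliver the (R)-carbinol by the aryl/alkyl rule as the hydroxy acid F5, which lactonises and rejoins the route at 14. The weak point of this detour is possible epimerisation at C4, next to the aryl ketone.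

Step 11.
- Risk: over-reduction, that is, hydrogenolysis of C4a–OH or of C2–O1. Both become more labile the moment the para phenols are free.
- Fallback: move the hydrogenolysis to a stage where the C4a–O bond does not yet exist, and let the hydride step do the final deprotection. Setting out from 13, H2 and Pd/C would give the bisphenol ketone F6. Ac2O and pyridine would give the diacetate ketone F7, and buffered mCPBA the diacetate lactone F8. LiAlH4 (work-up near neutral pH) would open the lactone and cleave both aryl acetates in one operation, which rejoins the route at 16. The cost is one more step and a less electron-rich migrating group in the oxygen insertion.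

Step 3.
- Risk: the enantioselectivity may be insufficient, ethyl transfer from zinc may compete, or the facial sense may be opposite to that inferred by analogy. In the last case (S)-BINOL would be used.
- Fallback: replace C–C bond-forming induction by asymmetric reduction. Setting out from 1, addition of lithium trimethylsilylacetylide (5, n-BuLi, THF, −78 °C) would give the racemic carbinol F9, and MnO2 would give the ynone F10. Midland reduction with (S)-Alpine-Borane (B-isopinocampheyl-9-borabicyclo[3.3.1]nonane from (−)-α-pinene) treats the linear alkynyl group as the small substituent, and it should return the (S)-alcohol and rejoin the route at 6.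

Step 4.
- Risk: the ionisation-prone bromide 4 may decompose before it is alkylated. The alkoxide may remove silicon prematurely. Propargyl–allenyl isomerisation would cost configuration at C2.
- Fallback: avoid both the bromide and the sodium alkoxide. Setting out from 3, methyl chloroformate and pyridine would give the branched allylic methyl carbonate F11. Tsuji–Trost etherification with the zinc alkoxide of 6 (Et2Zn 0.5 equiv, Pd(OAc)2, 2-(di-tert-butylphosphino)biphenyl, THF, rt) proceeds through a π-allyl complex of divalent palladium that is attacked at the unhindered terminus. It should give the linear (E)-ether and rejoin the route at 7, which would be isolated and desilylated (K2CO3, MeOH) to 8.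

## Further compounds

F1 | step 6 | benzyl[(1E,3R)-3-[4-(benzyloxy)-3-methoxyphenyl]-3-{[(E)-3-[4-(benzyloxy)-3-methoxyphenyl]prop-2-en-1-yl]oxy}prop-1-en-1-yl]dimethylsilane | C[Si](C)(Cc1ccccc1)/C=C/[C@@H](OC/C=C/c1ccc(OCc2ccccc2)c(OC)c1)c1ccc(OCc2ccccc2)c(OC)c1
F2 | step 6 | benzyl[2,6-diaryl-3-oxabicyclo[3.2.0]heptan-7-yl]dimethylsilane, ring configuration as in 11, C7 epimers | COc1cc([C@@H]2C([Si](C)(C)Cc6ccccc6)[C@@H]3[C@H]2CO[C@H]3c4ccc(OCc5ccccc5)c(OC)c4)ccc1OCc1ccccc1
F3 | step 9 | tert-butyldimethylsilyl enol ether of 13 (C3a=C4a double bond) | COc1cc(C2=C(O[Si](C)(C)C(C)(C)C)[C@@H]3[C@H]2CO[C@H]3c4ccc(OCc5ccccc5)c(OC)c4)ccc1OCc1ccccc1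
F4 | step 9 | 4-[4-(benzyloxy)-3-methoxybenzoyl]-2-[4-(benzyloxy)-3-methoxyphenyl]oxolane-3-carboxylic acid, C3/C4 cis, C2/C3 trans | COc1cc(C(=O)[C@@H]2CO[C@@H](c3ccc(OCc4ccccc4)c(OC)c3)[C@@H]2C(=O)O)ccc1OCc1ccccc1
F5 | step 9 | hydroxy acid, (R) at C4a, ring as in F4 | COc1cc([C@H](O)[C@@H]2CO[C@@H](c3ccc(OCc4ccccc4)c(OC)c3)[C@@H]2C(=O)O)ccc1OCc1ccccc1
F6 | step 11 | 4,7-bis(4-hydroxy-3-methoxyphenyl)-3-oxabicyclo[3.2.0]heptan-6-one, configuration as in 13 | COc1cc([C@@H]2C(=O)[C@@H]3[C@H]2CO[C@H]3c4ccc(O)c(OC)c4)ccc1O
F7 | step 11 | 4,7-bis(4-acetoxy-3-methoxyphenyl)-3-oxabicyclo[3.2.0]heptan-6-one, configuration as in 13 | COc1cc([C@@H]2C(=O)[C@@H]3[C@H]2CO[C@H]3c4ccc(OC(C)=O)c(OC)c4)ccc1OC(C)=O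
F8 | step 11 | 4,8-bis(4-acetoxy-3-methoxyphenyl)-3,7-dioxabicyclo[3.3.0]octan-2-one, configuration as in 14 | COc1cc([C@@H]2OC(=O)[C@@H]3[C@H]2CO[C@H]3c4ccc(OC(C)=O)c(OC)c4)ccc1OC(C)=O
F9 | step 3 | rac-1-[4-(benzyloxy)-3-methoxyphenyl]-3-(trimethylsilyl)prop-2-yn-1-ol | C[Si](C)(C)C#CC(O)c1ccc(OCc2ccccc2)c(OC)c1
F10 | step 3 | 1-[4-(benzyloxy)-3-methoxyphenyl]-3-(trimethylsilyl)prop-2-yn-1-one | C[Si](C)(C)C#CC(=O)c1ccc(OCc2ccccc2)c(OC)c1
F11 | step 4 | rac-1-[4-(benzyloxy)-3-methoxyphenyl]prop-2-en-1-yl methyl carbonate | C=CC(OC(=O)OC)c1ccc(OCc2ccccc2)c(OC)c1
A1 | alternative 1 | (5R,6R)-5-[(E)-2-[4-(benzyloxy)-3-methoxyphenyl]ethenyl]-6-[3-methoxy-4-(tosyloxy)phenyl]-1,3-dioxan-4-one | O=C1OCO[C@@H](c2ccc(OS(=O)(=O)c3ccc(C)cc3)c(OC)c2)[C@H]1/C=C/c1ccc(OCc2ccccc2)c(OC)c1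
A2 | alternative 1 | (1R,4R,5S,8R)-4-[4-(benzyloxy)-3-methoxyphenyl]-8-[3-methoxy-4-(tosyloxy)phenyl]-3,7-dioxabicyclo[3.3.0]octan-2-one | COc1cc([C@@H]2OC(=O)[C@@H]3[C@H]2CO[C@H]3c4ccc(OS(=O)(=O)c5ccc(C)cc5)c(OC)c4)ccc1OCc1ccccc1
A3 | alternative 2 | [(2R,3S)-3-[4-(benzyloxy)-3-methoxyphenyl]oxiran-2-yl]methanol (cis) | OC[C@H]1O[C@H]1c1ccc(OCc2ccccc2)c(OC)c1
A4 | alternative 2 | dimethyl 2-[4-(benzyloxy)-3-methoxybenzylidene]malonate | COC(=O)C(=Cc1ccc(OCc2ccccc2)c(OC)c1)C(=O)OC
A5 | alternative 2 | methyl 4,8-bis[4-(benzyloxy)-3-methoxyphenyl]-2-oxo-3,7-dioxabicyclo[3.3.0]octane-1-carboxylate, cis-fused, both aryl groups exo | COc1cc([C@@H]2OC(=O)[C@]3(C(=O)OC)[C@H]2CO[C@H]3c4ccc(OCc5ccccc5)c(OC)c4)ccc1OCc1ccccc1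
A6 | alternative 3 | dimethyl 2,3-bis[4-(benzyloxy)-3-methoxybenzoyl]butanedioate (epimerising) | COC(=O)C(C(=O)c1ccc(OCc2ccccc2)c(OC)c1)C(C(=O)OC)C(=O)c1ccc(OCc2ccccc2)c(OC)c1
A7 | alternative 3 | 4,8-bis[4-(benzyloxy)-3-methoxyphenyl]-3,7-dioxabicyclo[3.3.0]octane-2,6-dione, cis-fused, both aryl groups exo | COc1cc([C@@H]2OC(=O)[C@@H]3[C@H]2C(=O)O[C@H]3c4ccc(OCc5ccccc5)c(OC)c4)ccc1OCc1ccccc1
A8 | alternative 3 | (1R,2S,3S,4R)-1,4-bis[4-(benzyloxy)-3-methoxyphenyl]-2,3-bis(hydroxymethyl)butane-1,4-diol | COc1cc([C@H](O)[C@H](CO)[C@@H](CO)[C@@H](O)c2ccc(OCc3ccccc3)c(OC)c2)ccc1OCc1ccccc1
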